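The target is the shikimate triester methyl (3R,4S,5R)-3-acetoxy-4,5-bis{[(2R)-2-methylbutanoyl]oxy}cyclohex-1-ene-1-carboxylate. Everything rests on cutting its C1–C6 bond (C1 = ester-bearing sp2 carbon, C3 = acetoxy carbon, C6 = ring CH2). That bond, flanked by a latent C4=C5 alkene, the C3 oxygen and a C2 oxygen that is eliminated later, is the imprint of a Claisen rearrangement. Heating a D-galactal that carries a vinyl group on C5 and an acetonide on O3/O4 joins glycal C2 to the vinyl terminus, cleaves the pyran C5–O bond and closes the carbocycle as a formylcyclohexene in one operation. Galactal C4 survives untouched as target C3.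

Key step: step 4

Assumption: D-galactal 1 is bought as such (its commercial triacetate would add one Zemplén deacetylation). Carbohydrate numbering is used for 1–4 (vinyl carbons of 4 = C6 and C7); "target C…" always means the numbering of the final cyclohexene.

Step 1
Reactants: 1 D-galactal
Product: 2 3,4-O-isopropylidene-D-galactal
Conditions: Me2C(OMe)2, PPTS (cat.), acetone, 0 °C to rt; Et3N quench, aqueous work-up
Reagents that add atoms: 2,2-dimethoxypropane, COC(C)(C)OC
Why: Acid-catalysed transketalisation under equilibrating conditions places the isopropylidene group on the cis-3,4-diol as a five-membered dioxolane in preference to the 4,6-dioxane, the weak pyridinium acid spares the enol ether, and any mixed ketal on O6 is lost on work-up.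

Step 2
Reactants: 2 3,4-O-isopropylidene-D-galactal
Product: 3 3,4-O-isopropylidene-D-galactal 6-aldehyde (C6 oxidised to CHO; C3, C4 and C5 unchanged)
Conditions: (COCl)2, DMSO, CH2Cl2, −78 °C; Et3N, −78 to 0 °C
Reagents that add atoms: none
Why: Swern oxidation: the alkoxysulfonium ylide from activated DMSO collapses at low temperature to the aldehyde without over-oxidation, the enol ether and the ketal are inert to it, and the cold, brief exposure to Et3N leaves the α-alkoxy centre C5 in place.

Step 3
Reactants: 3 3,4-O-isopropylidene-D-galactal 6-aldehyde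
Product: 4 5-vinyl-3,4-O-isopropylidene-D-galactal (1,5-anhydro-2,6,7-trideoxy-3,4-O-isopropylidene-D-lyxo-hepta-1,6-dienitol)
Conditions: Ph3PCH3Br, KN(SiMe3)2, THF, 0 °C; then 3, −78 °C to rt
Reagents that add atoms: methyltriphenylphosphonium bromide, C[P+](c1ccccc1)(c1ccccc1)c1ccccc1.[Br-]
Why: Wittig methylenation with a non-stabilised ylide adds to the aldehyde at −78 °C faster than it enolises it, so the C5 centre that will steer the rearrangement is carried into the vinyl compound.

Step 4
Reactants: 4 5-vinyl-3,4-O-isopropylidene-D-galactal
Product: 5 (1S,5S,6R)-5,6-(isopropylidenedioxy)cyclohex-3-ene-1-carbaldehyde (formyl trans to both dioxolane oxygens; this is the enantiomer that D-galactal delivers)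
Conditions: 1,2-dichlorobenzene (degassed, dilute), 240 °C, sealed base-washed tube, Ar
Reagents that add atoms: none
Why: The O5–C1=C2 enol ether and the C5–CH=CH2 unit of 4 form an allyl vinyl ether that undergoes a concerted, suprafacial [3,3]-sigmatropic shift: the C2–C7 bond forms while the C5–O5 bond breaks, C5=C6 becomes the ring alkene and C1 emerges as the formyl group. The closest known reaction is the thermal aliphatic Claisen rearrangement of 5-vinyl glycals (2-vinyl-3,4-dihydro-2H-pyrans) to cyclohex-3-enecarbaldehydes. The six-membered carbocycle is closed pericyclically through a boat-like, bicyclo[2.2.2]-shaped transition state imposed by the pyran ring, formally a 6-endo-trig attack of C2 on the vinyl terminus. The one new stereocentre (C1 of 5, S) is dictated by galactal C5: the vinyl group sits on the same face as O3 and O4, so the new C–C bond can only form on that face and the formyl group ends trans to the two dioxolane oxygens. The step needs nothing beyond this intramolecular chirality transfer, because the tether excludes any other transition state, galactal C3 and C4 are spectators, and a neutral, acid-free, dilute medium should keep the enol ether, the acetonide and the β-alkoxy aldehyde intact. The new centre is erased in step 6, so only the untouched galactal C4 (target C3) carries stereochemical information forward.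

Step 5
Reactants: 5 (1S,5S,6R)-5,6-(isopropylidenedioxy)cyclohex-3-ene-1-carbaldehyde
Product: 7 methyl (1S,5S,6R)-5,6-(isopropylidenedioxy)cyclohex-3-ene-1-carboxylate, via carboxylic acid 6 (not isolated)
Conditions: NaClO2, NaH2PO4, 2-methyl-2-butene, t-BuOH/H2O, 0 °C to rt; extract into CH2Cl2, dry; then TMSCHN2, MeOH, 0 °C
Reagents that add atoms: sodium chlorite, [Na+].[O-]Cl=O; trimethylsilyldiazomethane, C[Si](C)(C)C=[N+]=[N-]
Why: Pinnick (chlorite) oxidation converts the aldehyde into the acid at buffered pH while 2-methyl-2-butene traps the hypochlorous acid that would attack the ring alkene, and non-basic methylation of the acid with TMSCHN2/MeOH gives the ester without triggering β-elimination, so no stereocentre is touched.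

Step 6
Reactants: 7 methyl (1S,5S,6R)-5,6-(isopropylidenedioxy)cyclohex-3-ene-1-carboxylate
Product: 9 methyl (3S)-3-hydroxycyclohexa-1,4-diene-1-carboxylate, via ring-opened hemiketal 8 (not isolated)
Conditions: LiN(SiMe3)2 (1.1 equiv), THF, −78 to 0 °C; AcOH quench
Reagents that add atoms: none
Why: E1cB elimination: the ester enolate expels the β-oxygen (former galactal O3), the hemiketal alkoxide sheds acetone, and the product is held as its lithium alkoxide, which cannot lose oxide to give an arene; this creates the target C1=C2 bond and frees the C3 hydroxyl, whose configuration (from galactal C4) is untouched, and an amide base is chosen because an amidine base is too weak to enolise a simple ester.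

Step 7
Reactants: 9 methyl (3S)-3-hydroxycyclohexa-1,4-diene-1-carboxylate
Product: 10 methyl (1S,5R,6R)-5-hydroxy-7-oxabicyclo[4.1.0]hept-3-ene-3-carboxylate (4,5-epoxide cis to the C3 hydroxyl in target numbering)
Conditions: VO(acac)2 (5 mol %), t-BuOOH (in decane), CH2Cl2, 0 °C to rt
Reagents that add atoms: tert-butyl hydroperoxide, CC(C)(C)OO
Why: Vanadium-catalysed hydroxyl-directed epoxidation: the alkyl peroxide bound to the vanadium alkoxide of the C3 hydroxyl delivers oxygen to the same face of the electron-rich C4=C5 alkene, setting C4 and C5 cis to the hydroxyl, while the electron-poor conjugated C1=C2 alkene does not react.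

Step 8
Reactants: 10 methyl (1S,5R,6R)-5-hydroxy-7-oxabicyclo[4.1.0]hept-3-ene-3-carboxylate; 11 (R)-2-methylbutanoic acid
Product: 12 methyl 5-O-[(2R)-2-methylbutanoyl]shikimate (3-OH and 4-OH cis, 5-acyloxy trans to 4-OH)
Conditions: Ti(OiPr)4 (1.5 equiv), 11 (1.5 equiv), CH2Cl2, rt; aqueous tartaric acid work-up
Reagents that add atoms: none
Why: Ti(OiPr)4-mediated opening of a 2,3-epoxy alcohol by a carboxylic acid: titanium bridging the C3 alkoxide and the epoxide oxygen activates the ring and the carboxylate attacks the distal carbon C5 with inversion (also the trans-diaxial, inductively favoured site of cis-3-oxy-4,5-epoxycyclohexenes), which sets the 4,5-trans/3,4-cis pattern and puts the first (R)-acyl group on O5.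

Step 9
Reactants: 12 methyl 5-O-[(2R)-2-methylbutanoyl]shikimate
Product: 14 methyl (3R,4S,5R)-3-acetoxy-4-hydroxy-5-{[(2R)-2-methylbutanoyl]oxy}cyclohex-1-ene-1-carboxylate, via cyclic orthoacetate 13 (not isolated)
Conditions: MeC(OMe)3, CSA (cat.), CH2Cl2, rt; then 80% aq. AcOH, rt
Reagents that add atoms: trimethyl orthoacetate, CC(OC)(OC)OC; water, O
Why: Cyclic orthoester formation on the cis-3,4-diol followed by kinetic acid hydrolysis: the hemiorthoester collapses to the ester on the pseudoaxial oxygen, which in the shikimate half-chair (O4 and O5 equatorial) is the allylic O3, so the acetate is placed on O3 and the equatorial C4 hydroxyl stays free without relying on reactivity differences between the two hydroxyls.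

Step 10
Reactants: 14 methyl (3R,4S,5R)-3-acetoxy-4-hydroxy-5-{[(2R)-2-methylbutanoyl]oxy}cyclohex-1-ene-1-carboxylate; 11 (R)-2-methylbutanoic acid
Product: 15 methyl (3R,4S,5R)-3-acetoxy-4,5-bis{[(2R)-2-methylbutanoyl]oxy}cyclohex-1-ene-1-carboxylate (CNP0132712.1)
Conditions: DCC, DMAP (cat.), CH2Cl2, 0 °C to rt
Reagents that add atoms: none
Why: Steglich esterification: the O-acylisourea from DCC is relayed by DMAP as an acylpyridinium that should acylate the remaining equatorial C4 hydroxyl at 0 °C faster than the neighbouring acetate migrates, and the simple α-alkyl acid keeps its (R) centre under these conditions.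

Compound list
1 | D-galactal | OC[C@H]1OC=C[C@@H](O)[C@H]1O | starting material
2 | 3,4-O-isopropylidene-D-galactal | OC[C@H]1OC=C[C@H]2OC(C)(C)O[C@@H]12 | intermediate
3 | 3,4-O-isopropylidene-D-galactal 6-aldehyde | O=C[C@H]1OC=C[C@H]2OC(C)(C)O[C@@H]12 | intermediate
4 | 5-vinyl-3,4-O-isopropylidene-D-galactal (1,5-anhydro-2,6,7-trideoxy-3,4-O-isopropylidene-D-lyxo-hepta-1,6-dienitol) | C=C[C@H]1OC=C[C@H]2OC(C)(C)O[C@@H]12 | intermediate
5 | (1S,5S,6R)-5,6-(isopropylidenedioxy)cyclohex-3-ene-1-carbaldehyde | O=C[C@H]1CC=C[C@@H]2OC(C)(C)O[C@H]12 | intermediate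
6 | (1S,5S,6R)-5,6-(isopropylidenedioxy)cyclohex-3-ene-1-carboxylic acid | O=C(O)[C@H]1CC=C[C@@H]2OC(C)(C)O[C@H]12 | intermediate
7 | methyl (1S,5S,6R)-5,6-(isopropylidenedioxy)cyclohex-3-ene-1-carboxylate | COC(=O)[C@H]1CC=C[C@@H]2OC(C)(C)O[C@H]12 | intermediate
8 | methyl (3S)-3-[(2-hydroxypropan-2-yl)oxy]cyclohexa-1,4-diene-1-carboxylate (formed as its lithium alkoxide) | COC(=O)C1=C[C@@H](OC(C)(C)O)C=CC1 | intermediate
9 | methyl (3S)-3-hydroxycyclohexa-1,4-diene-1-carboxylate | COC(=O)C1=C[C@@H](O)C=CC1 | intermediate
10 | methyl (1S,5R,6R)-5-hydroxy-7-oxabicyclo[4.1.0]hept-3-ene-3-carboxylate | COC(=O)C1=C[C@@H](O)[C@H]2O[C@H]2C1 | intermediate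
11 | (R)-2-methylbutanoic acid | CC[C@@H](C)C(=O)O | starting material
12 | methyl 5-O-[(2R)-2-methylbutanoyl]shikimate | O[C@@H]1[C@H](O)C=C(C(=O)OC)C[C@H]1OC(=O)[C@H](C)CC | intermediate
13 | methyl 3,4-O-(1-methoxyethylidene)-5-O-[(2R)-2-methylbutanoyl]shikimate (orthoester carbon as a mixture of epimers) | COC1(C)O[C@@H]2[C@H](O1)C=C(C(=O)OC)C[C@H]2OC(=O)[C@H](C)CC | intermediate
14 | methyl (3R,4S,5R)-3-acetoxy-4-hydroxy-5-{[(2R)-2-methylbutanoyl]oxy}cyclohex-1-ene-1-carboxylate | O[C@@H]1[C@H](OC(C)=O)C=C(C(=O)OC)C[C@H]1OC(=O)[C@H](C)CC | intermediate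
15 | methyl (3R,4S,5R)-3-acetoxy-4,5-bis{[(2R)-2-methylbutanoyl]oxy}cyclohex-1-ene-1-carboxylate | CC[C@@H](C)C(=O)O[C@@H]1[C@H](OC(C)=O)C=C(C(=O)OC)C[C@H]1OC(=O)[C@H](C)CC | target

Total step count: 10. Longest linear sequence: 10 steps (1 to 15); acid 11 is purchased.

Steps most likely to fail

Step 4. At 240 °C the glycal may ionise at its allylic C3–O bond or polymerise on traces of acid, and the β-alkoxy aldehyde may lose its ketal oxygen and then aromatise. The fallback sets out from 4 and keeps the same bond construction but runs it as an organoaluminium-promoted rearrangement. With iBu3Al in toluene at −78 °C to rt, the Lewis acid should trigger the C2–C7 bond formation at low temperature and reduce the aldehyde in the flask. This would give [(1R,5S,6R)-5,6-(isopropylidenedioxy)cyclohex-3-en-1-yl]methanol F1. Oxidation of F1 with TEMPO/PhI(OAc)2 in MeCN–H2O would give acid 6, where the route is rejoined at the methylation of step 5.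

Step 6. The amide base may also remove the doubly allylic C6–H of the product, which would lead to double-bond migration or, after loss of the C3 oxygen, to an arene; the enolate may also eliminate sluggishly. The fallback sets out from aldehyde 5 and moves the elimination to the aldehyde level, where a weak amine base suffices. DBU in CH2Cl2 at 0 °C should give (3S)-3-hydroxycyclohexa-1,4-diene-1-carbaldehyde F2. Chlorite oxidation as in step 5 would give (3S)-3-hydroxycyclohexa-1,4-diene-1-carboxylic acid F3, and TMSCHN2/MeOH would return dienol 9.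

Step 9. The hemiorthoester may collapse toward O4, or the acetyl group may migrate from O3 to the cis O4 during hydrolysis, so that the acetate ends on the wrong oxygen. The fallback sets out from epoxy alcohol 10 and installs the acetate while only one hydroxyl exists. Ac2O/pyridine should give methyl (1S,5R,6S)-5-acetoxy-7-oxabicyclo[4.1.0]hept-3-ene-3-carboxylate F4. Opening F4 at C5 with cesium (R)-2-methylbutanoate (Cs2CO3 with excess 11, DMF, about 60 °C) follows the innate distal, trans-diaxial preference of this cis-3-oxy epoxide and would give 14, where the route is rejoined.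

Further compounds
F1 | step 4 | [(1R,5S,6R)-5,6-(isopropylidenedioxy)cyclohex-3-en-1-yl]methanol | OC[C@H]1CC=C[C@@H]2OC(C)(C)O[C@H]12
F2 | step 6 | (3S)-3-hydroxycyclohexa-1,4-diene-1-carbaldehyde | O=CC1=C[C@@H](O)C=CC1
F3 | step 6 | (3S)-3-hydroxycyclohexa-1,4-diene-1-carboxylic acid | O=C(O)C1=C[C@@H](O)C=CC1
F4 | step 9 | methyl (1S,5R,6S)-5-acetoxy-7-oxabicyclo[4.1.0]hept-3-ene-3-carboxylate | COC(=O)C1=C[C@@H](OC(C)=O)[C@H]2O[C@H]2C1
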